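**Retrosynthetic overview**
- Endgame: the two acetates, removal of a temporary 6,7-acetonide, a Heck coupling of a C9 vinyl group with purchased 4-bromofuran-2(5H)-one (the route never closes the butenolide ring), and C4 ketone → enol triflate → methyl for C3=C4/C18.
- Key disconnection: C5–C10 and C8–C9 are cut together, which opens rings A and B to one acyclic alkene–enal–ketone. In the forward direction a hydrogen-atom-transfer radical conjugate addition closes ring A, and the enolate it leaves closes ring B by aldol addition in the same flask.
- Enabling feature: the run C5(CH3, quaternary)–C10(H)–C9(CH3, C11)–C8(CH3, OH) along ring B, with C5–C10 shared by rings A and B. C5–CH3 is read as C5=CH2 plus a hydrogen atom, C10–C9–C11 as an enal, the C8 carbinol as a methyl ketone, and the trans-diequatorial C6/C7 diol as D-tartrate held in a dioxolane.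
- Precursor: D-tartrate acetonide → C2-symmetric diketone → mono enol triflate, joined at C4–C5 by a Ni/Cr coupling to (E)-2-methylhept-2-enedial (from hex-5-enal and methacrolein). The C4 hydroxyl is a temporary handle.
- Ring order: dioxolane (temporary, present from the start) → ring A → ring B (last). The butenolide is brought in intact.

Key step: step 6

Assumption and conventions: clerodane numbering (ring A = C1–C5, C10; ring B = C5–C10) is used for every intermediate, α is the face that carries the C5 and C9 methyl groups, and in step 5 the antipode of the chiral ligand that delivers the (R)-carbinol at C4 is taken, since its sense of induction on this substrate has to be matched by experiment.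

**Step 1**
Reactants: 1 dimethyl (4S,5S)-2,2-dimethyl-1,3-dioxolane-4,5-dicarboxylate (dimethyl 2,3-O-isopropylidene-D-tartrate)
Product: 2 (4S,5S)-N,N'-dimethoxy-N,N',2,2-tetramethyl-1,3-dioxolane-4,5-dicarboxamide (bis-Weinreb amide)
Conditions: MeNH(OMe)·HCl (5 equiv), i-PrMgCl (10 equiv), THF, −20 to 0 °C
Reagents that add atoms: N,O-dimethylhydroxylamine hydrochloride, CNOC.Cl
Why: Aminolysis of both esters by the magnesium amide (Weinreb amide formation) should leave untouched the two tartrate stereocentres, which become C6 and C7 of the target.

**Step 2**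
Reactants: 2 bis-Weinreb amide
Product: 3 1,1'-[(4S,5S)-2,2-dimethyl-1,3-dioxolane-4,5-diyl]diethanone (C2-symmetric diketone)
Conditions: MeMgBr (2.6 equiv), THF, −20 to 0 °C; aq NH4Cl
Reagents that add atoms: methylmagnesium bromide, C[Mg]Br
Why: The Weinreb ketone synthesis stops at the ketone stage, so each amide should take up one methyl group only, and the trans-dioxolane (the more stable epimer) keeps its configuration.

**Step 3**
Reactants: 3 C2-symmetric diketone
Product: 5 1-[(4S,5S)-5-acetyl-2,2-dimethyl-1,3-dioxolan-4-yl]ethenyl trifluoromethanesulfonate, via potassium enolate 4 (not isolated)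
Conditions: KN(SiMe3)2 (1.0 equiv), THF, −78 °C; then PhNTf2 (1.05 equiv), −78 to −20 °C; unreacted 3 recycled
Reagents that add atoms: N-phenylbis(trifluoromethanesulfonimide), O=S(=O)(N(c1ccccc1)S(=O)(=O)C(F)(F)F)C(F)(F)F
Why: Kinetic deprotonation by the bulky amide should take a methyl proton rather than the hindered ring methine, and because 3 is C2-symmetric either ketone gives the same vinyl triflate (enolate O-sulfonylation) with no stereocentre touched.

**Step 4**
Reactants: 6 hex-5-enal; 7 methacrolein (2-methylprop-2-enal)
Product: 8 (E)-2-methylhept-2-enedial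
Conditions: second-generation Hoveyda–Grubbs catalyst (3 mol %), 7 (5 equiv), CH2Cl2, 40 °C
Reagents that add atoms: none
Why: Olefin cross-metathesis of a terminal alkene with methacrolein is a selective pairing of a fast and a slow olefin and should give the trisubstituted enal as the thermodynamically preferred E isomer.

**Step 5**
Reactants: 5 mono enol triflate; 8 (E)-2-methylhept-2-enedial (1.5 equiv)
Product: 9 (2E,7R)-8-[(4R,5S)-5-acetyl-2,2-dimethyl-1,3-dioxolan-4-yl]-7-hydroxy-2-methylnona-2,8-dienal (clerodane C4 R, C6 R, C7 S)
Conditions: CrCl2 (4 equiv), NiCl2 (2 mol %), chiral N-[2-(4-isopropyl-4,5-dihydrooxazol-2-yl)-6-methylphenyl]methanesulfonamide ligand (4.4 equiv, recovered), Et3N (4.4 equiv), THF, 23 °C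
Reagents that add atoms: none
Why: In this Nozaki–Hiyama–Kishi coupling (nickel catalysis, divalent chromium as reductant) the alkenyl triflate is activated without harm to its own ketone, the chromium nucleophile should pick the unbranched saturated aldehyde of 8 ahead of the conjugated α-branched enal, and the temporary C4 carbinol centre (R, Si-face attack) is set by the chiral ligand on chromium.

**Step 6**
Reactants: 9 acyclic alkene–enal–ketone
Product: 12 trans-decalin hydroxy aldehyde (4α-OH; 5α-CH3; 6α,7β-O-isopropylidene; 8β-OH; 8α-CH3; 9α-CH3; 9β-CHO; 10β-H), via tertiary C5 radical 10 (not isolated), via monocyclic iron enolate 11 (not isolated)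
Conditions: Fe(acac)3 (30 mol %), PhSiH2(Oi-Pr) (2.5 equiv), i-PrOH (5 equiv), THF, 0.01 M, argon, 23 °C
Reagents that add atoms: none
Why: An iron hydride formed from Fe(acac)3 and the silane gives a hydrogen atom to the open CH2 end of the 1,1-disubstituted C5 alkene (this completes the C5 methyl group), the nucleophilic tertiary radical 10 adds to C10 of the enal, divalent iron reduces the α-formyl radical to the enolate 11, and 11 adds to the C8 methyl ketone, the closest known reaction type being the hydrogen-atom-transfer-initiated radical conjugate addition/aldol (radical–polar crossover) polycyclisation of alkene–enal–ketone substrates. Ring A closes in a 6-exo-trig radical mode through a chair in which the enal arm on C10, the C4 hydroxyl and the dioxolanyl group on C5 are equatorial and the new methyl is axial, which sets C5 and C10 trans (5α-CH3, 10β-H). The face of C5 is chosen by C6 in a Felkin–Anh-type arrangement reinforced by a C4–OH···O6 hydrogen bond: C7 lies anti to the larger C4 branch, the C6–O bond lies anti to the forming C5–C10 bond and C10 enters past the C6 hydrogen, so that O6 ends up equatorial. Ring B, the last ring, closes in a 6-(enolexo)-exo-trig aldol in which allylic 1,3-strain holds the C10–H bond in the plane of the C9=C11 enolate, so that C8 bonds to the face that leaves C11 equatorial (β) and the C9 methyl axial (α), while the iron bridge between enolate and ketone oxygens and the preference of the C8 methyl for the equatorial site give the axial 8β-OH cis to the formyl group. The trans-dioxolane holds C5 and C8 gauche for this closure and excludes the trans-decalin of opposite sense at C5/C10, which would need a diaxial diol. The step needs hydrogen-atom transfer to the electron-neutral terminal alkene ahead of the electron-poor trisubstituted enal, and cyclisation ahead of a 1,5-hydrogen shift from C1 and of enolate protonation, which the polarity match of a tertiary alkyl radical with an enal, high dilution and a nearly aprotic medium should secure.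

**Step 7**
Reactants: 12 trans-decalin hydroxy aldehyde
Product: 13 4-oxo aldehyde (C4 ketone; otherwise as 12)
Conditions: Dess–Martin periodinane (1.3 equiv), CH2Cl2, 0 to 23 °C
Reagents that add atoms: none
Why: Dess–Martin oxidation should convert the only secondary alcohol into the C4 ketone (erasing the temporary C4 stereocentre) under near-neutral conditions that spare the retro-aldol-prone β-hydroxy aldehyde and cannot touch the tertiary C8 alcohol.

**Step 8**
Reactants: 13 4-oxo aldehyde
Product: 14 9β-vinyl 4-ketone (CHO replaced by CH=CH2)
Conditions: RhCl(PPh3)3 (5 mol %), TMSCHN2 (1.5 equiv), PPh3 (1.2 equiv), i-PrOH (2 equiv), THF, 23 °C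
Reagents that add atoms: (trimethylsilyl)diazomethane, C[Si](C)(C)C=[N+]=[N-]
Why: This rhodium-catalysed methylenation is a Wittig reaction with salt-free ylide formed slowly in situ, it is selective for aldehydes over ketones and nearly neutral, and so it should convert the neopentyl aldehyde without retro-aldol opening of ring B.

**Step 9**
Reactants: 14 9β-vinyl 4-ketone
Product: 16 C3=C4 enol triflate, via dipotassium enolate alkoxide 15 (not isolated)
Conditions: KN(SiMe3)2 (2.2 equiv), THF, −78 °C; then PhNTf2 (1.1 equiv), −78 to 0 °C
Reagents that add atoms: N-phenylbis(trifluoromethanesulfonimide), O=S(=O)(N(c1ccccc1)S(=O)(=O)C(F)(F)F)C(F)(F)F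
Why: Because C5 is quaternary the C4 ketone can enolise only toward C3, so enolate O-sulfonylation (vinyl triflate synthesis) should give one regioisomer while the second equivalent of base merely parks the hindered C8 hydroxyl as its alkoxide.

**Step 10**
Reactants: 16 C3=C4 enol triflate
Product: 17 4-methyl-3-ene (ring A complete; 9β-vinyl; 8β-OH; 6,7-acetonide)
Conditions: Fe(acac)3 (10 mol %), MeMgBr (3 equiv), THF/NMP, −20 °C
Reagents that add atoms: methylmagnesium bromide, C[Mg]Br
Why: Iron-catalysed Kumada-type cross-coupling of alkenyl triflates with MeMgBr is fast at low temperature even next to a quaternary centre and should install C18 with the C3=C4 double bond fixed in place, the vinyl group and the acetonide being inert.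

**Step 11**
Reactants: 17 4-methyl-3-ene; 18 4-bromofuran-2(5H)-one
Product: 19 6,7-O-isopropylidene dienyl butenolide ((E)-C11=C12 joined to C13 of the butenolide)
Conditions: Pd(OAc)2 (10 mol %), n-Bu4NCl (1 equiv), NaHCO3 (2.5 equiv), DMF, 60 °C
Reagents that add atoms: none
Why: In this Heck reaction zerovalent palladium inserts into the vinylogous acyl bromide, the only monosubstituted alkene inserts with carbon bonding to its CH2 end, and syn β-hydride elimination (quaternary C9 has no hydrogen) should give the E diene, the trisubstituted C3=C4 alkene being too hindered to react.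

**Step 12**
Reactants: 19 acetonide
Product: 20 6α,7β,8β-triol
Conditions: AcOH/H2O (4:1), 45 °C
Reagents that add atoms: none
Why: Acid-catalysed acetal hydrolysis is eased by the strain of the trans-fused dioxolane, so aqueous acetic acid should suffice and the tertiary C8 alcohol, both alkenes of the diene, C3=C4 and the butenolide should survive.

**Step 13**
Reactants: 20 triol
Product: 21 6α,7β-diacetoxy-8β-hydroxy-neo-cleroda-3,11E,13-trien-15,16-olide (CNP0383656.1)
Conditions: Ac2O (6 equiv), pyridine, DMAP (10 mol %), 23 °C
Reagents that add atoms: acetic anhydride, CC(=O)OC(C)=O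
Why: DMAP-catalysed acylation should esterify the two secondary equatorial alcohols, while the tertiary axial C8 hydroxyl next to quaternary C9 stays free at room temperature.

**Compound list**
1 | dimethyl (4S,5S)-2,2-dimethyl-1,3-dioxolane-4,5-dicarboxylate | COC(=O)[C@H]1OC(C)(C)O[C@@H]1C(=O)OC | starting material
2 | (4S,5S)-bis-Weinreb amide of 2,3-O-isopropylidene-D-tartaric acid | CON(C)C(=O)[C@H]1OC(C)(C)O[C@@H]1C(=O)N(C)OC | intermediate
3 | 1,1'-[(4S,5S)-2,2-dimethyl-1,3-dioxolane-4,5-diyl]diethanone | CC(=O)[C@H]1OC(C)(C)O[C@@H]1C(C)=O | intermediate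
4 | potassium enolate of 3 (methyl side, mono) | CC(=O)[C@H]1OC(C)(C)O[C@@H]1C(=C)[O-].[K+] | intermediate
5 | 1-[(4S,5S)-5-acetyl-2,2-dimethyl-1,3-dioxolan-4-yl]ethenyl triflate | CC(=O)[C@H]1OC(C)(C)O[C@@H]1C(=C)OS(=O)(=O)C(F)(F)F | intermediate
6 | hex-5-enal | C=CCCCC=O | starting material
7 | methacrolein | CC(=C)C=O | starting material
8 | (E)-2-methylhept-2-enedial | O=CCCC/C=C(\C)C=O | intermediate
9 | acyclic alkene–enal–ketone (C4 R, C6 R, C7 S) | CC(=O)[C@H]1OC(C)(C)O[C@@H]1C(=C)[C@H](O)CCC/C=C(\C)C=O | intermediate
10 | tertiary C5 radical | CC(=O)[C@H]1OC(C)(C)O[C@@H]1[C](C)[C@H](O)CCC/C=C(\C)C=O | intermediate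
11 | monocyclic iron enolate, ring A closed (drawn as the free enol) | CC(=O)[C@H]1OC(C)(C)O[C@@H]1[C@@]2(C)[C@H](O)CCC[C@@H]2C(C)=CO | intermediate
12 | trans-decalin hydroxy aldehyde | CC1(C)O[C@H]2[C@H](O1)[C@](C)(O)[C@](C)(C=O)[C@H]3CCC[C@@H](O)[C@]23C | intermediate
13 | 4-oxo aldehyde | CC1(C)O[C@H]2[C@H](O1)[C@](C)(O)[C@](C)(C=O)[C@H]3CCCC(=O)[C@]23C | intermediate
14 | 9β-vinyl 4-ketone | CC1(C)O[C@H]2[C@H](O1)[C@](C)(O)[C@](C)(C=C)[C@H]3CCCC(=O)[C@]23C | intermediate
15 | dipotassium C3=C4 enolate / C8 alkoxide | CC1(C)O[C@H]2[C@H](O1)[C@](C)([O-])[C@](C)(C=C)[C@H]3CCC=C([O-])[C@]23C.[K+].[K+] | intermediate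
16 | C3=C4 enol triflate | CC1(C)O[C@H]2[C@H](O1)[C@](C)(O)[C@](C)(C=C)[C@H]3CCC=C(OS(=O)(=O)C(F)(F)F)[C@]23C | intermediate
17 | 4-methyl-3-ene with 9β-vinyl group | CC1(C)O[C@H]2[C@H](O1)[C@](C)(O)[C@](C)(C=C)[C@H]3CCC=C(C)[C@]23C | intermediate
18 | 4-bromofuran-2(5H)-one | BrC1=CC(=O)OC1 | starting material
19 | 6,7-O-isopropylidene dienyl butenolide | CC1(C)O[C@H]2[C@H](O1)[C@](C)(O)[C@](C)(/C=C/C4=CC(=O)OC4)[C@H]3CCC=C(C)[C@]23C | intermediate
20 | 6α,7β,8β-triol | O[C@H]1[C@H](O)[C@](C)(O)[C@](C)(/C=C/C2=CC(=O)OC2)[C@H]2CCC=C(C)[C@]12C | intermediate
21 | 6α,7β-diacetoxy-8β-hydroxy-neo-cleroda-3,11E,13-trien-15,16-olide | CC(=O)O[C@H]1[C@H](OC(C)=O)[C@](C)(O)[C@](C)(/C=C/C2=CC(=O)OC2)[C@H]2CCC=C(C)[C@]12C | target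

**Step count**
Total: 13 steps. Longest linear sequence: 12 steps (steps 1–3 and 5–13).

**Steps most likely to fail**

*Step 6.* What may go wrong:
- poor facial selectivity when the C5 radical attacks C10;
- a 1,5-hydrogen shift from C1;
- oxa-Michael addition of the C4 hydroxyl to the enal;
- protonation of the enolate before ring B closes.

The fallback sets out from 9 and comes back at 12. It takes the two ring closures apart. Compound 9 is cyclised with Fe(acac)3 and PhSiH3 in ethanol, a protic medium in which the reaction should stop at the monocyclic keto aldehyde F1 (ring A closed, C9 as a mixture of epimers). Unwanted C5/C10 diastereomers are removed at this stage. Ring B is then closed in a separate, reversible enamine aldol (pyrrolidine, AcOH, CH2Cl2). This is a 6-enolexo aldolisation under thermodynamic control, in which both C9 epimers should converge through the common enamine on 12.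

*Step 5.* What may go wrong is competing addition to the conjugated aldehyde of 8 and weak ligand control at C4. The fallback sets out from 5 and comes back at 9. The enal is built only after the coupling, so the chromium reagent meets a single aldehyde.
- Ozonolysis of cyclopentene in methanol with TsOH, then NaHCO3 and Me2S, gives 5,5-dimethoxypentanal F2.
- The same Ni/Cr coupling of 5 with F2 gives the allylic alcohol acetal F3, whose C4 epimers can be separated.
- The acyclic dimethyl acetal is hydrolysed ahead of the dioxolane (LiBF4, wet MeCN) to the hydroxy aldehyde F4, which is in equilibrium with its lactol.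
- A Wittig reaction with 2-(triphenylphosphoranylidene)propanal gives 9.

*Step 11.* What may go wrong is base-induced decay of the bromobutenolide during a slow insertion of the neopentyl-type vinyl group. The fallback sets out from 17 and comes back at 19. It reverses the polarity of the coupling. Cross-metathesis of 17 with vinylboronic acid pinacol ester (second-generation Hoveyda–Grubbs catalyst, CH2Cl2, reflux) gives the (E)-alkenylboronate F5. Suzuki–Miyaura coupling of F5 with 18 (Pd(dppf)Cl2, K3PO4, THF/H2O, 40 °C) then gives 19 at lower temperature and with shorter exposure of 18 to base.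

**Further compounds**
F1 | step 6 | monocyclic keto aldehyde (ring A closed, C9 epimers) | CC(=O)[C@H]1OC(C)(C)O[C@@H]1[C@@]2(C)[C@H](O)CCC[C@@H]2C(C)C=O
F2 | step 5 | 5,5-dimethoxypentanal | COC(OC)CCCC=O
F3 | step 5 | allylic alcohol acetal | CC(=O)[C@H]1OC(C)(C)O[C@@H]1C(=C)[C@H](O)CCCC(OC)OC
F4 | step 5 | hydroxy aldehyde (open form) | CC(=O)[C@H]1OC(C)(C)O[C@@H]1C(=C)[C@H](O)CCCC=O
F5 | step 11 | (E)-alkenylboronic acid pinacol ester | CC1(C)O[C@H]2[C@H](O1)[C@](C)(O)[C@](C)(/C=C/B4OC(C)(C)C(C)(C)O4)[C@H]3CCC=C(C)[C@]23C
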